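**Plan**
1. The target is read as epigallocatechin-(4β→6)-epigallocatechin 3-O-gallate with the ester on the lower unit (upper unit 2R,3R,4S; lower unit 2R,3R). Retrosynthetic cuts, in order: the gallate ester C–O; C4–C4a of the lower pyran (ring F); the O1–C2 aryl ether of the lower unit; the interflavan bond C4 (upper)–C6 (ring D).
2. Enabling feature: ring D is a phloroglucinol ring with C6 para to O1. Before ring F exists, the two carbons ortho to O1 (later C4a and C8) are equivalent, so closing C4–C4a on an open ring D that already carries the upper unit can only give the 4→6 isomer.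
3. Forward order: (−)-epigallocatechin supplies rings A, B and C as a benzylated, 8-bromo-capped C4 electrophile. It is joined to an ortho-blocked phloroglucinol (open ring D), debrominated, etherified with an epoxy alcohol that carries ring E, then ring F is closed, the gallate is attached and all benzyl groups are removed.
4. Stereochemistry: upper C2/C3 come from (−)-epigallocatechin; upper C4 from attack anti to the 3-benzyloxy group; lower C3 and C2 from a Sharpless kinetic resolution, with C2 then inverted in the Mitsunobu step. The ring closure touches neither.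

Key step: step 11

Assumption: 1, 6, 10, 11 and 16 are taken as commercially available; bromine serves only as a removable blocking group.

**Route**

Step 1
Reactants: 1 (−)-epigallocatechin
Product: 2 5,7,3',4',5'-penta-O-benzyl-(−)-epigallocatechin
Conditions: BnBr (5.5 equiv), K2CO3, DMF, 0 °C to rt
Reagents that add atoms: benzyl bromide, BrCc1ccccc1
Why: Williamson etherification in which carbonate deprotonates only the five phenols, so the secondary 3-OH stays free and C2/C3 are not touched.

Step 2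
Reactants: 2 5,7,3',4',5'-penta-O-benzyl-(−)-epigallocatechin
Product: 3 3,5,7,3',4',5'-hexa-O-benzyl-(−)-epigallocatechin
Conditions: NaH, BnBr, DMF, 0 °C to rt
Reagents that add atoms: benzyl bromide, BrCc1ccccc1
Why: Williamson etherification of the sodium alkoxide masks the upper 3-OH, which would otherwise compete as the alcohol partner in step 10 and as an acyl acceptor in step 12, and which is released with the other benzyl groups at the end.

Step 3
Reactants: 3 3,5,7,3',4',5'-hexa-O-benzyl-(−)-epigallocatechin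
Product: 4 4β-(2-ethoxyethoxy)-3,5,7,3',4',5'-hexa-O-benzyl-(−)-epigallocatechin
Conditions: DDQ (2 equiv), 2-ethoxyethanol (excess), CH2Cl2, rt
Reagents that add atoms: 2-ethoxyethanol, CCOCCO
Why: DDQ benzylic oxidation abstracts hydride from C4 to give the cation stabilised by the ring A oxygens, and the alcohol should add anti to the 3-benzyloxy group, setting the 4β (3,4-trans, 4S) ether.

Step 4
Reactants: 4 4β-(2-ethoxyethoxy)-3,5,7,3',4',5'-hexa-O-benzyl-(−)-epigallocatechin
Product: 5 8-bromo-4β-(2-ethoxyethoxy)-3,5,7,3',4',5'-hexa-O-benzyl-(−)-epigallocatechin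
Conditions: NBS (1.0 equiv), CH2Cl2, −78 to 0 °C
Reagents that add atoms: N-bromosuccinimide, O=C1CCC(=O)N1Br
Why: Electrophilic aromatic bromination should go to C8 of ring A (ortho to O1 and 7-OBn, para to 5-OBn), the most reactive nuclear position, and the bromine there stops the electrophile from condensing with itself in step 6.

Step 5
Reactants: 6 3,5-bis(benzyloxy)phenol
Product: 7 3,5-bis(benzyloxy)-2,6-dibromophenol
Conditions: NBS (2.05 equiv), i-Pr2NH (10 mol %), CH2Cl2, 0 °C
Reagents that add atoms: N-bromosuccinimide, O=C1CCC(=O)N1Br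
Why: Amine-mediated ortho-selective electrophilic bromination of a phenol should brominate both carbons ortho to OH (each also para to a benzyloxy group), leaving only the carbon between the two benzyloxy groups free.

Step 6
Reactants: 5 8-bromo-4β-(2-ethoxyethoxy)-3,5,7,3',4',5'-hexa-O-benzyl-(−)-epigallocatechin; 7 3,5-bis(benzyloxy)-2,6-dibromophenol (4 equiv)
Product: 8 3,5-bis(benzyloxy)-2,6-dibromo-4-[8-bromo-3,5,7,3',4',5'-hexa-O-benzyl-(−)-epigallocatechin-4β-yl]phenol
Conditions: TMSOTf (0.5 equiv), CH2Cl2, −78 to −40 °C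
Reagents that add atoms: none
Why: Lewis-acid-mediated Friedel–Crafts coupling through the flavan-4-yl cation, in which the only free nuclear carbon of 7 (para to OH) should attack C4 anti to the 3-benzyloxy group and so set the upper C4 as 4β (3,4-trans), while the 8-bromine excludes self-condensation at C8 of 5.

Step 7
Reactants: 8 3,5-bis(benzyloxy)-2,6-dibromo-4-[8-bromo-3,5,7,3',4',5'-hexa-O-benzyl-(−)-epigallocatechin-4β-yl]phenol
Product: 9 3,5-bis(benzyloxy)-4-[3,5,7,3',4',5'-hexa-O-benzyl-(−)-epigallocatechin-4β-yl]phenol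
Conditions: Pd(PPh3)4 (10 mol %), HCO2Na (6 equiv), DMF, 90 °C
Reagents that add atoms: none
Why: Palladium-catalysed transfer hydrodehalogenation (oxidative addition of zerovalent palladium into each C–Br bond, formate exchange, decarboxylation to the hydride, reductive elimination) should remove the three bromines without touching benzyl ethers or stereocentres, freeing the two equivalent ortho carbons of ring D.

Step 8
Reactants: 10 3,4,5-tris(benzyloxy)benzaldehyde; 11 vinylmagnesium bromide
Product: 12 rac-1-[3,4,5-tris(benzyloxy)phenyl]prop-2-en-1-ol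
Conditions: THF, −20 to 0 °C; H2O work-up
Reagents that add atoms: none
Why: Grignard 1,2-addition to the aldehyde gives the racemic secondary allylic alcohol needed for the resolution.

Step 9
Reactants: 12 rac-1-[3,4,5-tris(benzyloxy)phenyl]prop-2-en-1-ol
Product: 13 (S)-[(2R)-oxiran-2-yl][3,4,5-tris(benzyloxy)phenyl]methanol (erythro)
Conditions: Ti(OiPr)4 (0.2 equiv), L-(+)-diisopropyl tartrate (0.25 equiv), t-BuOOH (0.6 equiv), 4 Å molecular sieves, CH2Cl2, −20 °C
Reagents that add atoms: tert-butyl hydroperoxide, CC(C)(C)OO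
Why: Sharpless kinetic resolution, in which the L-(+)-tartrate catalyst should epoxidise the (R)-enantiomer of 12 fast and on the face that gives the erythro epoxy alcohol, setting the (R)-oxirane carbon (future C3) and selecting the (S)-carbinol carbon (future C2), while (S)-12 is left behind and separated.

Step 10
Reactants: 9 3,5-bis(benzyloxy)-4-[3,5,7,3',4',5'-hexa-O-benzyl-(−)-epigallocatechin-4β-yl]phenol; 13 (S)-[(2R)-oxiran-2-yl][3,4,5-tris(benzyloxy)phenyl]methanol
Product: 14 (2R)-2-{(R)-[3,4,5-tris(benzyloxy)phenyl](aryloxy)methyl}oxirane, aryloxy being the phenoxy group of 9 (threo)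
Conditions: PPh3, DIAD, THF, 0 °C to rt
Reagents that add atoms: none
Why: Mitsunobu etherification, in which the phenoxide displaces the oxyphosphonium group with inversion (S to R at the future C2) and leaves the oxirane untouched, giving the threo aryl ether that maps onto a 2,3-cis ring F.

Step 11
Reactants: 14 (2R)-2-{(R)-[3,4,5-tris(benzyloxy)phenyl](aryloxy)methyl}oxirane
Product: 15 3,5,7,3',4',5'-hexa-O-benzylepigallocatechin-(4β→6)-5,7,3',4',5'-penta-O-benzylepigallocatechin (lower unit 2R,3R, 3-OH free)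
Conditions: AuCl3 (5 mol %), AgOTf (15 mol %), ClCH2CH2Cl (high dilution), 0 °C to rt
Reagents that add atoms: none
Why: Trivalent gold (AuCl3 activated by AgOTf) should coordinate the oxirane oxygen, and ring D then attacks the terminal epoxide carbon C4 through a carbon ortho to O1, after which the Wheland intermediate rearomatises with proton transfer to the C3 alkoxide; the closest known reaction type is the gold-catalysed intramolecular Friedel–Crafts epoxy-arene cyclialkylation of aryl glycidyl-type ethers to 3-chromanols. Ring F closes in the 6-endo-tet mode, which should win over 5-exo attack at C3 because that carbon is hindered by the aryl and aryloxy groups on C2 and inductively deactivated by the C2–O bond. No stereocentre is formed: C4 becomes CH2, the C3–O bond is never broken so the (R)-oxirane carbon becomes the (3R)-carbinol, and C2 (R) is untouched, so the 2,3-cis relation follows from the threo arrangement in 14. The step needs site selectivity among seven arenes and between a C6- and a C8-linked product: ring D is the only phloroglucinol-type ring that can reach C4 through a six-membered transition state, and its two ortho carbons are equivalent because the upper unit sits para to O1, so either closure gives the same 4→6 constitution. Because the benzylic C2–O1 bond and the interflavan bond are acid-labile, a catalytic aprotic Lewis acid at or below room temperature is chosen.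

Step 12
Reactants: 15 3,5,7,3',4',5'-hexa-O-benzylepigallocatechin-(4β→6)-5,7,3',4',5'-penta-O-benzylepigallocatechin; 16 3,4,5-tris(benzyloxy)benzoic acid
Product: 17 lower-unit 3-O-[3,4,5-tris(benzyloxy)benzoyl] ester of 15
Conditions: DCC, DMAP, CH2Cl2, rt
Reagents that add atoms: none
Why: Steglich esterification should acylate the only free hydroxyl (lower 3-OH) with retention at C3, the upper 3-oxygen being benzylated.

Step 13
Reactants: 17 lower-unit 3-O-[3,4,5-tris(benzyloxy)benzoyl] ester of 15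
Product: 18 epigallocatechin-(4β→6)-epigallocatechin 3-O-gallate (target)
Conditions: H2 (1 atm), Pd(OH)2/C, THF/MeOH/H2O, rt
Reagents that add atoms: none
Why: Heterogeneous hydrogenolysis should cleave all fourteen benzyl ethers (thirteen aryl, one alkyl) without affecting the ester, the interflavan bond or any stereocentre.

**Compound list**
1 | (−)-epigallocatechin, (2R,3R) | C1c2c(O)cc(O)cc2O[C@H](c2cc(O)c(O)c(O)c2)[C@@H]1O | starting material
2 | 5,7,3',4',5'-penta-O-benzyl-(−)-epigallocatechin | C1c2c(OCc3ccccc3)cc(OCc3ccccc3)cc2O[C@H](c2cc(OCc3ccccc3)c(OCc3ccccc3)c(OCc3ccccc3)c2)[C@@H]1O | intermediate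
3 | 3,5,7,3',4',5'-hexa-O-benzyl-(−)-epigallocatechin | C1c2c(OCc3ccccc3)cc(OCc3ccccc3)cc2O[C@H](c2cc(OCc3ccccc3)c(OCc3ccccc3)c(OCc3ccccc3)c2)[C@@H]1OCc1ccccc1 | intermediate
4 | 4β-(2-ethoxyethoxy)-3,5,7,3',4',5'-hexa-O-benzyl-(−)-epigallocatechin (2R; 2,3-cis; 3,4-trans; 4S) | CCOCCO[C@H]1c2c(OCc3ccccc3)cc(OCc3ccccc3)cc2O[C@H](c2cc(OCc3ccccc3)c(OCc3ccccc3)c(OCc3ccccc3)c2)[C@@H]1OCc1ccccc1 | intermediate
5 | 8-bromo-4β-(2-ethoxyethoxy)-3,5,7,3',4',5'-hexa-O-benzyl-(−)-epigallocatechin | CCOCCO[C@H]1c2c(OCc3ccccc3)cc(OCc3ccccc3)c(Br)c2O[C@H](c2cc(OCc3ccccc3)c(OCc3ccccc3)c(OCc3ccccc3)c2)[C@@H]1OCc1ccccc1 | intermediate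
6 | 3,5-bis(benzyloxy)phenol | Oc1cc(OCc2ccccc2)cc(OCc2ccccc2)c1 | starting material
7 | 3,5-bis(benzyloxy)-2,6-dibromophenol | Oc1c(Br)c(OCc2ccccc2)cc(OCc2ccccc2)c1Br | intermediate
8 | 3,5-bis(benzyloxy)-2,6-dibromo-4-[8-bromo-3,5,7,3',4',5'-hexa-O-benzyl-(−)-epigallocatechin-4β-yl]phenol | Oc1c(Br)c(OCc2ccccc2)c(c(OCc2ccccc2)c1Br)[C@H]1c2c(OCc3ccccc3)cc(OCc3ccccc3)c(Br)c2O[C@H](c2cc(OCc3ccccc3)c(OCc3ccccc3)c(OCc3ccccc3)c2)[C@@H]1OCc1ccccc1 | intermediate
9 | 3,5-bis(benzyloxy)-4-[3,5,7,3',4',5'-hexa-O-benzyl-(−)-epigallocatechin-4β-yl]phenol | Oc1cc(OCc2ccccc2)c(c(OCc2ccccc2)c1)[C@H]1c2c(OCc3ccccc3)cc(OCc3ccccc3)cc2O[C@H](c2cc(OCc3ccccc3)c(OCc3ccccc3)c(OCc3ccccc3)c2)[C@@H]1OCc1ccccc1 | intermediate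
10 | 3,4,5-tris(benzyloxy)benzaldehyde | O=Cc1cc(OCc2ccccc2)c(OCc2ccccc2)c(OCc2ccccc2)c1 | starting material
11 | vinylmagnesium bromide | C=C[Mg]Br | starting material
12 | rac-1-[3,4,5-tris(benzyloxy)phenyl]prop-2-en-1-ol | OC(C=C)c1cc(OCc2ccccc2)c(OCc2ccccc2)c(OCc2ccccc2)c1 | intermediate
13 | (S)-[(2R)-oxiran-2-yl][3,4,5-tris(benzyloxy)phenyl]methanol (erythro) | O[C@@H](c1cc(OCc2ccccc2)c(OCc2ccccc2)c(OCc2ccccc2)c1)[C@H]1CO1 | intermediate
14 | (2R)-2-{(R)-[3,4,5-tris(benzyloxy)phenyl](aryloxy)methyl}oxirane, aryloxy = phenoxy group of 9 (threo) | O(c1cc(OCc2ccccc2)c(c(OCc2ccccc2)c1)[C@H]1c2c(OCc3ccccc3)cc(OCc3ccccc3)cc2O[C@H](c2cc(OCc3ccccc3)c(OCc3ccccc3)c(OCc3ccccc3)c2)[C@@H]1OCc1ccccc1)[C@H](c1cc(OCc2ccccc2)c(OCc2ccccc2)c(OCc2ccccc2)c1)[C@H]1CO1 | intermediate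
15 | 3,5,7,3',4',5'-hexa-O-benzylepigallocatechin-(4β→6)-5,7,3',4',5'-penta-O-benzylepigallocatechin (lower 3-OH free) | O[C@@H]1Cc2c(cc(OCc3ccccc3)c([C@H]3c4c(OCc5ccccc5)cc(OCc5ccccc5)cc4O[C@H](c4cc(OCc5ccccc5)c(OCc5ccccc5)c(OCc5ccccc5)c4)[C@@H]3OCc3ccccc3)c2OCc2ccccc2)O[C@@H]1c1cc(OCc2ccccc2)c(OCc2ccccc2)c(OCc2ccccc2)c1 | intermediate
16 | 3,4,5-tris(benzyloxy)benzoic acid | OC(=O)c1cc(OCc2ccccc2)c(OCc2ccccc2)c(OCc2ccccc2)c1 | starting material
17 | lower-unit 3-O-[3,4,5-tris(benzyloxy)benzoyl] ester of 15 | O=C(O[C@@H]1Cc2c(cc(OCc3ccccc3)c([C@H]3c4c(OCc5ccccc5)cc(OCc5ccccc5)cc4O[C@H](c4cc(OCc5ccccc5)c(OCc5ccccc5)c(OCc5ccccc5)c4)[C@@H]3OCc3ccccc3)c2OCc2ccccc2)O[C@@H]1c1cc(OCc2ccccc2)c(OCc2ccccc2)c(OCc2ccccc2)c1)c1cc(OCc2ccccc2)c(OCc2ccccc2)c(OCc2ccccc2)c1 | intermediate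
18 | epigallocatechin-(4β→6)-epigallocatechin 3-O-gallate (ester on the lower unit) | O=C(O[C@@H]1Cc2c(cc(O)c([C@H]3c4c(O)cc(O)cc4O[C@H](c4cc(O)c(O)c(O)c4)[C@@H]3O)c2O)O[C@@H]1c1cc(O)c(O)c(O)c1)c1cc(O)c(O)c(O)c1 | target

**Count and risks**
Total step count: 13. Longest linear sequence: 10 steps (1, 2, 3, 4, 6, 7, 10, 11, 12, 13).

Step 11 (key ring closure). The Lewis acid may ionise the benzylic C2–O1 ether or the interflavan bond of the large substrate faster than it activates the epoxide, so that fragmentation or scrambling of the two units competes with closure. The fallback sets out from 6 and 13 and comes back at 15; it closes the same bond on the simple ether and forms the interflavan bond afterwards under halogen-capping control. Mitsunobu etherification of 6 with 13 (PPh3, DIAD) should give (2R)-2-{(R)-[3,5-bis(benzyloxy)phenoxy][3,4,5-tris(benzyloxy)phenyl]methyl}oxirane F1. The same gold-catalysed epoxy-arene closure should turn F1 into 2, which can be compared with the sample from step 1. NBS should brominate 2 at C8 to 8-bromo-5,7,3',4',5'-penta-O-benzyl-(−)-epigallocatechin F2. TMSOTf-mediated coupling of F2 with 5 can then take place only at C6 and should give 8-bromo-hexa-O-benzylepigallocatechin-(4β→6)-8-bromo-penta-O-benzylepigallocatechin F3. Palladium-catalysed formate reduction as in step 7 should remove both bromines and give 15.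

Step 6 (interflavan coupling). Attack by the hindered, bromine-deactivated carbon of 7 may be so slow that the cation from 5 is consumed by oligomerisation through C6 of another molecule or by elimination to the flav-3-ene. The fallback sets out from 6 and comes back at 9; it replaces halogen blocking by steric shielding on a ring that carries no deactivating substituent. Silylation of 6 (TIPSCl, imidazole) should give [3,5-bis(benzyloxy)phenoxy]triisopropylsilane F4. In the TMSOTf coupling with 5 the bulky silyloxy group should screen both ortho carbons and direct attack to the para carbon, giving the silyl ether of the 8-bromo analogue of 9, F5. TBAF should release 3,5-bis(benzyloxy)-4-[8-bromo-hexa-O-benzylepigallocatechin-4β-yl]phenol F6. Palladium-catalysed formate reduction of the single bromide should give 9.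

Step 9 (kinetic resolution). The titanium alkoxide may ionise the doubly activated (benzylic and allylic) alcohol or open the acid-labile epoxy alcohol during the long reaction time a resolution needs, and half of the material is lost by design. The fallback sets out from 12 and comes back at 13; it separates the enantiomers enzymatically and epoxidises under milder, substrate-directed control. Acylation of 12 with vinyl acetate and immobilised lipase B from Candida antarctica should convert only the (R)-enantiomer into (R)-1-[3,4,5-tris(benzyloxy)phenyl]prop-2-enyl acetate F7. Methanolysis (K2CO3, MeOH) should give (R)-1-[3,4,5-tris(benzyloxy)phenyl]prop-2-en-1-ol F8. Hydroxyl-directed epoxidation of F8 (VO(acac)2, t-BuOOH, toluene, 0 °C) should give mainly the erythro epoxy alcohol 13, which is separated from its threo isomer.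

**Further compounds**
F1 | step 11 | (2R)-2-{(R)-[3,5-bis(benzyloxy)phenoxy][3,4,5-tris(benzyloxy)phenyl]methyl}oxirane | O(c1cc(OCc2ccccc2)cc(OCc2ccccc2)c1)[C@H](c1cc(OCc2ccccc2)c(OCc2ccccc2)c(OCc2ccccc2)c1)[C@H]1CO1
F2 | step 11 | 8-bromo-5,7,3',4',5'-penta-O-benzyl-(−)-epigallocatechin | C1c2c(OCc3ccccc3)cc(OCc3ccccc3)c(Br)c2O[C@H](c2cc(OCc3ccccc3)c(OCc3ccccc3)c(OCc3ccccc3)c2)[C@@H]1O
F3 | step 11 | 8-bromo-3,5,7,3',4',5'-hexa-O-benzylepigallocatechin-(4β→6)-8-bromo-5,7,3',4',5'-penta-O-benzylepigallocatechin | O[C@@H]1Cc2c(c(Br)c(OCc3ccccc3)c([C@H]3c4c(OCc5ccccc5)cc(OCc5ccccc5)c(Br)c4O[C@H](c4cc(OCc5ccccc5)c(OCc5ccccc5)c(OCc5ccccc5)c4)[C@@H]3OCc3ccccc3)c2OCc2ccccc2)O[C@@H]1c1cc(OCc2ccccc2)c(OCc2ccccc2)c(OCc2ccccc2)c1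
F4 | step 6 | [3,5-bis(benzyloxy)phenoxy]triisopropylsilane | CC(C)[Si](C(C)C)(C(C)C)Oc1cc(OCc2ccccc2)cc(OCc2ccccc2)c1
F5 | step 6 | {3,5-bis(benzyloxy)-4-[8-bromo-3,5,7,3',4',5'-hexa-O-benzyl-(−)-epigallocatechin-4β-yl]phenoxy}triisopropylsilane | CC(C)[Si](C(C)C)(C(C)C)Oc1cc(OCc2ccccc2)c(c(OCc2ccccc2)c1)[C@H]1c2c(OCc3ccccc3)cc(OCc3ccccc3)c(Br)c2O[C@H](c2cc(OCc3ccccc3)c(OCc3ccccc3)c(OCc3ccccc3)c2)[C@@H]1OCc1ccccc1
F6 | step 6 | 3,5-bis(benzyloxy)-4-[8-bromo-3,5,7,3',4',5'-hexa-O-benzyl-(−)-epigallocatechin-4β-yl]phenol | Oc1cc(OCc2ccccc2)c(c(OCc2ccccc2)c1)[C@H]1c2c(OCc3ccccc3)cc(OCc3ccccc3)c(Br)c2O[C@H](c2cc(OCc3ccccc3)c(OCc3ccccc3)c(OCc3ccccc3)c2)[C@@H]1OCc1ccccc1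
F7 | step 9 | (R)-1-[3,4,5-tris(benzyloxy)phenyl]prop-2-enyl acetate | CC(=O)O[C@@H](c1cc(OCc2ccccc2)c(OCc2ccccc2)c(OCc2ccccc2)c1)C=C
F8 | step 9 | (R)-1-[3,4,5-tris(benzyloxy)phenyl]prop-2-en-1-ol | O[C@@H](c1cc(OCc2ccccc2)c(OCc2ccccc2)c(OCc2ccccc2)c1)C=C
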